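**Plan**

- Numbering: ring A is the methyl benzoate ring (C1 CO2Me, C2 OH, C4 bearing ester oxygen O4). Ring B is primed (C1' bearing carbonyl C7', C2' OH, C3' Me, C4' OMe, C5' Cl, C6' Me).
- Cuts, in retrosynthetic order: C5'–Cl; then the two ring B bonds C5'–C6' and C1'–C2'; then the O4–C7' ester bond; last the C5–CH3 bond of ring A.
- Enabling feature: the C6' methyl, C6', C1' and C7' form a but-2-ynoate already esterified to O4 of ring A. C2'–C5' with O2', the C3' methyl and O4' form a 1,3-dioxygenated 2-methylbuta-1,3-diene, so a 1-methoxy-1-silyloxy diene brings in O2'–H free and O4' methylated.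
- Forward order: ring A is bought and given its C5 methyl; O4 is acylated with but-2-ynoic acid; ring B is built on that ynoate by cycloaddition and aromatisation; chlorination at C5' ends the route.
- Stereochemistry: the target has no stereocentre and no stereogenic double bond; the single stereocentre of the cycloadduct vanishes on aromatisation.

Key step: step 6

Assumption: enol ether 9 is drawn as its E isomer and diene 11 as its 1Z isomer. Either geometry would lead to the same aromatic ring, because both carbons lose their configuration on aromatisation.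

**Route**

Step 1
Reactants: 1 methyl 2,4-dihydroxy-3,6-dimethylbenzoate
Product: 3 methyl 5-formyl-2,4-dihydroxy-3,6-dimethylbenzoate, via alpha-chloro ether 2 (not isolated)
Conditions: Cl2CHOMe (1.2 equiv), TiCl4 (2.2 equiv), CH2Cl2, 0 °C to rt; then ice-cold 1 M HCl
Reagents that add atoms: dichloromethyl methyl ether, COC(Cl)Cl; water, O
Why: Rieche formylation: TiCl4 bound at the O4 phenoxide should deliver the chloro(methoxy)carbenium electrophile to C5, the only unsubstituted ring carbon (ortho to O4, para to O2), and aqueous work-up hydrolyses the alpha-chloro ether 2 to the aldehyde.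

Step 2
Reactants: 3 methyl 5-formyl-2,4-dihydroxy-3,6-dimethylbenzoate
Product: 4 methyl 2,4-dihydroxy-3,5,6-trimethylbenzoate
Conditions: H2 (3 atm), 10% Pd/C, AcOH, HCl (cat.), 40 °C
Reagents that add atoms: none
Why: Catalytic hydrogenolysis of a hydroxybenzaldehyde: the aldehyde is reduced to the benzylic alcohol, whose C–O bond is activated by the ortho O4–H and para O2–H and should be cleaved on Pd/C in acid to leave the C5 methyl, while ester and arene are not reduced.

Step 3
Reactants: 4 methyl 2,4-dihydroxy-3,5,6-trimethylbenzoate; 5 but-2-ynoic acid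
Product: 6 methyl 4-(but-2-ynoyloxy)-2-hydroxy-3,5,6-trimethylbenzoate
Conditions: N,N'-dicyclohexylcarbodiimide (1.1 equiv), 4-(dimethylamino)pyridine (0.05 equiv), CH2Cl2, −10 °C to rt
Reagents that add atoms: none
Why: Steglich esterification: O2–H is held in a hydrogen bond to the ester carbonyl, so the carbodiimide-activated acid should acylate the unchelated O4–H, whose two flanking methyls still admit the slim linear but-2-ynoyl group; the catalyst is kept low and cold to limit its conjugate addition to the ynoate.

Step 4
Reactants: 7 methyl 2-methyl-3-oxobutanoate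
Product: 9 methyl (E)-3-methoxy-2-methylbut-2-enoate, via dimethyl ketal 8 (not isolated)
Conditions: HC(OMe)3 (1.5 equiv), H2SO4 (cat.), neat, rt; then distillation
Reagents that add atoms: trimethyl orthoformate, COC(OC)OC
Why: Acid-catalysed ketalisation by the orthoformate followed by acid-catalysed thermal loss of methanol from ketal 8 (enol ether formation) should give the conjugated enol ether, expected mainly as the E isomer.

Step 5
Reactants: 9 methyl (E)-3-methoxy-2-methylbut-2-enoate
Product: 11 (1Z)-1,3-dimethoxy-2-methyl-1-(trimethylsilyloxy)buta-1,3-diene, via lithium dienolate 10 (not isolated)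
Conditions: LiN(i-Pr)2 (1.1 equiv), THF, −78 °C; then Me3SiCl (1.2 equiv), −78 °C to rt; pentane, filtration, distillation under reduced pressure
Reagents that add atoms: chlorotrimethylsilane, C[Si](C)(C)Cl
Why: Vinylogous (gamma) deprotonation of the beta-alkoxy enoate at the C4 methyl, the only position whose anion is conjugated with the ester, then O-silylation of dienolate 10: the standard silyl ketene acetal preparation of 1-alkoxy-1-silyloxy dienes.

Step 6
Reactants: 6 methyl 4-(but-2-ynoyloxy)-2-hydroxy-3,5,6-trimethylbenzoate; 11 (1Z)-1,3-dimethoxy-2-methyl-1-(trimethylsilyloxy)buta-1,3-diene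
Product: 15 methyl 2-hydroxy-4-[(2-hydroxy-4-methoxy-3,6-dimethylbenzoyl)oxy]-3,5,6-trimethylbenzoate, via O2-silylated butynoate 12 (not isolated), via cyclohexadiene ketal 13 (not isolated), via bis(trimethylsilyl) ether 14 (not isolated)
Conditions: N,O-bis(trimethylsilyl)acetamide (1.3 equiv), PhMe, 60 °C; then 11 (2.5 equiv), 120 °C, sealed tube; then 1 M HCl, THF, rt
Reagents that add atoms: none
Why: The donor-rich diene 11 and the acceptor ynoate 12 should combine in a concerted but strongly asynchronous [4+2] cycloaddition (equally describable as Mukaiyama–Michael attack of C5' on C6' followed by 6-exo-trig closure of C1' onto the C2' oxocarbenium carbon), forming C5'–C6' and C1'–C2' and giving the cyclohexa-1,4-diene ketal 13. The closest known reaction type is the Diels–Alder/aromatisation of 1-alkoxy-1-silyloxy-1,3-dienes with alkynoates to salicylates. Ring B is the only ring closed, a six-membered carbocycle made by cycloaddition; 1,4-elimination of methanol across C2'/C5' then aromatises it to the aryl silyl ether 14, and dilute acid frees both phenols. No stereocentre is set: the ketal carbon C2' of 13 is racemic and becomes aromatic. The step needs regioselectivity, which the oxygen donors at C2' and C4' secure by making the CH2 terminus C5' the nucleophilic end that meets the beta carbon C6' of the ynoate, so methyl ends at C6', OMe at C4' and OH at C2'. It also needs the acid-sensitive diene to survive, which is why O2–H of ring A is silylated beforehand, and the aryl ester makes the ynoate a better dienophile than an alkyl ester would be.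

Step 7
Reactants: 15 methyl 2-hydroxy-4-[(2-hydroxy-4-methoxy-3,6-dimethylbenzoyl)oxy]-3,5,6-trimethylbenzoate
Product: 16 methyl 4-[(3-chloro-6-hydroxy-4-methoxy-2,5-dimethylbenzoyl)oxy]-2-hydroxy-3,5,6-trimethylbenzoate (chlorine at C5')
Conditions: N-chlorosuccinimide (1.05 equiv), DMF, 0 °C to rt
Reagents that add atoms: N-chlorosuccinimide, O=C1CCC(=O)N1Cl
Why: Electrophilic aromatic chlorination: C5' is the only aromatic C–H of 15, ortho to the O4' methyl ether and para to O2'–H, whereas ring A has no free position and is less electron-rich, so one equivalent of reagent should chlorinate C5' only.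

**Compound list**

1 | methyl 2,4-dihydroxy-3,6-dimethylbenzoate | COC(=O)c1c(C)cc(O)c(C)c1O | starting material
2 | methyl 5-[chloro(methoxy)methyl]-2,4-dihydroxy-3,6-dimethylbenzoate (racemic, titanium-bound in the flask) | COC(Cl)c1c(C)c(C(=O)OC)c(O)c(C)c1O | intermediate
3 | methyl 5-formyl-2,4-dihydroxy-3,6-dimethylbenzoate | COC(=O)c1c(C)c(C=O)c(O)c(C)c1O | intermediate
4 | methyl 2,4-dihydroxy-3,5,6-trimethylbenzoate | COC(=O)c1c(C)c(C)c(O)c(C)c1O | intermediate
5 | but-2-ynoic acid | CC#CC(=O)O | starting material
6 | methyl 4-(but-2-ynoyloxy)-2-hydroxy-3,5,6-trimethylbenzoate | CC#CC(=O)Oc1c(C)c(C)c(C(=O)OC)c(O)c1C | intermediate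
7 | methyl 2-methyl-3-oxobutanoate (racemic) | COC(=O)C(C)C(C)=O | starting material
8 | methyl 3,3-dimethoxy-2-methylbutanoate (racemic) | COC(=O)C(C)C(C)(OC)OC | intermediate
9 | methyl (E)-3-methoxy-2-methylbut-2-enoate | COC(=O)/C(C)=C(\C)OC | intermediate
10 | lithium (1E)-1,3-dimethoxy-2-methylbuta-1,3-dien-1-olate | C=C(OC)/C(C)=C(/OC)[O-].[Li+] | intermediate
11 | (1Z)-1,3-dimethoxy-2-methyl-1-(trimethylsilyloxy)buta-1,3-diene | C=C(OC)/C(C)=C(/OC)O[Si](C)(C)C | intermediate
12 | methyl 4-(but-2-ynoyloxy)-3,5,6-trimethyl-2-(trimethylsilyloxy)benzoate | CC#CC(=O)Oc1c(C)c(C)c(C(=O)OC)c(O[Si](C)(C)C)c1C | intermediate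
13 | 4-(methoxycarbonyl)-2,5,6-trimethyl-3-(trimethylsilyloxy)phenyl 4,6-dimethoxy-2,5-dimethyl-6-(trimethylsilyloxy)cyclohexa-1,4-diene-1-carboxylate (racemic) | CC1=C(C(=O)Oc2c(C)c(C)c(C(=O)OC)c(O[Si](C)(C)C)c2C)C(OC)(O[Si](C)(C)C)C(C)=C(OC)C1 | intermediate
14 | methyl 4-{[4-methoxy-3,6-dimethyl-2-(trimethylsilyloxy)benzoyl]oxy}-3,5,6-trimethyl-2-(trimethylsilyloxy)benzoate | COC(=O)c1c(C)c(C)c(OC(=O)c2c(C)cc(OC)c(C)c2O[Si](C)(C)C)c(C)c1O[Si](C)(C)C | intermediate
15 | methyl 2-hydroxy-4-[(2-hydroxy-4-methoxy-3,6-dimethylbenzoyl)oxy]-3,5,6-trimethylbenzoate | COC(=O)c1c(C)c(C)c(OC(=O)c2c(C)cc(OC)c(C)c2O)c(C)c1O | intermediate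
16 | methyl 4-[(3-chloro-6-hydroxy-4-methoxy-2,5-dimethylbenzoyl)oxy]-2-hydroxy-3,5,6-trimethylbenzoate | COC(=O)c1c(C)c(C)c(OC(=O)c2c(C)c(Cl)c(OC)c(C)c2O)c(C)c1O | target

**Count and risks**

Total steps: 7. Longest linear sequence: 5 steps (steps 1, 2, 3, 6, 7; the diene branch, steps 4 and 5, joins at step 6).

Steps most likely to fail:

1. Step 6 (cycloaddition and aromatisation). The beta-methyl ynoate may react so slowly that the ketene acetal diene is lost to desilylation or oligomerisation before the ring closes. The adduct may also eliminate silanol in place of methanol and so deliver the O2' methyl ether. Fallback: ring B is made by classical arene chemistry and joined by esterification. Setting out from 1, O4-selective methylation (MeI, K2CO3, acetone; the chelated O2–H stays) should give methyl 2-hydroxy-4-methoxy-3,6-dimethylbenzoate F1. Hydrolysis of the hindered ester (KOH, aqueous DMSO, 90 °C) should give 2-hydroxy-4-methoxy-3,6-dimethylbenzoic acid F2. Mixed-anhydride esterification of F2 with the ring A phenol 4 (trifluoroacetic anhydride, PhMe, rt) at its unchelated O4–H comes back to the route at 15; the chelated hydroxyls of both partners are expected to stay out of the reaction.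

2. Step 3 (O4 acylation with but-2-ynoic acid). Acylation may stall at the doubly ortho-substituted O4, so that the activated ynoic acid rearranges to the N-acylurea or is attacked at its beta carbon by the pyridine catalyst. Partial acylation at O2 may also erode the selectivity. Fallback: the cycloaddition is run on a simple ester and the hindered aryl ester is formed afterwards. Setting out from 5, O-alkylation of the carboxylate (BnBr, K2CO3, DMF, rt), which never activates the acyl carbon, should give benzyl but-2-ynoate F3. Heating F3 with diene 11 (PhMe, 120 °C) should give benzyl 4,6-dimethoxy-2,5-dimethyl-6-(trimethylsilyloxy)cyclohexa-1,4-diene-1-carboxylate F4, which should lose methanol to benzyl 4-methoxy-3,6-dimethyl-2-(trimethylsilyloxy)benzoate F5. Dilute HCl should then free benzyl 2-hydroxy-4-methoxy-3,6-dimethylbenzoate F6. Hydrogenolysis (H2, 10% Pd/C, EtOAc) should give 2-hydroxy-4-methoxy-3,6-dimethylbenzoic acid F2, which is esterified with 4 (trifluoroacetic anhydride, PhMe, rt) to come back to the route at 15.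

3. Step 7 (chlorination). The electrophile may attack the fully substituted ring A phenol para to O2–H (ipso chlorination with loss of aromaticity), chlorinate a benzylic methyl, or add a second chlorine. Fallback: the halogen is placed on a one-ring precursor and the depside bond is made last. Setting out from 1, chlorination of its only free ring position (SO2Cl2, Et2O, 0 °C) should give methyl 5-chloro-2,4-dihydroxy-3,6-dimethylbenzoate F7. O4 methylation (MeI, K2CO3, acetone) should give methyl 5-chloro-2-hydroxy-4-methoxy-3,6-dimethylbenzoate F8, and hydrolysis (KOH, aqueous DMSO, 90 °C) should give 5-chloro-2-hydroxy-4-methoxy-3,6-dimethylbenzoic acid F9. Esterification of F9 with 4 (trifluoroacetic anhydride, PhMe, rt) comes back to the route at the target 16.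

**Further compounds**

F1 | step 6 | methyl 2-hydroxy-4-methoxy-3,6-dimethylbenzoate | COC(=O)c1c(C)cc(OC)c(C)c1O
F2 | step 6 | 2-hydroxy-4-methoxy-3,6-dimethylbenzoic acid | OC(=O)c1c(C)cc(OC)c(C)c1O
F3 | step 3 | benzyl but-2-ynoate | CC#CC(=O)OCc1ccccc1
F4 | step 3 | benzyl 4,6-dimethoxy-2,5-dimethyl-6-(trimethylsilyloxy)cyclohexa-1,4-diene-1-carboxylate (racemic) | CC1=C(C(=O)OCc2ccccc2)C(OC)(O[Si](C)(C)C)C(C)=C(OC)C1
F5 | step 3 | benzyl 4-methoxy-3,6-dimethyl-2-(trimethylsilyloxy)benzoate | COc1cc(C)c(C(=O)OCc2ccccc2)c(O[Si](C)(C)C)c1C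
F6 | step 3 | benzyl 2-hydroxy-4-methoxy-3,6-dimethylbenzoate | COc1cc(C)c(C(=O)OCc2ccccc2)c(O)c1C
F7 | step 7 | methyl 5-chloro-2,4-dihydroxy-3,6-dimethylbenzoate | COC(=O)c1c(C)c(Cl)c(O)c(C)c1O
F8 | step 7 | methyl 5-chloro-2-hydroxy-4-methoxy-3,6-dimethylbenzoate | COC(=O)c1c(C)c(Cl)c(OC)c(C)c1O
F9 | step 7 | 5-chloro-2-hydroxy-4-methoxy-3,6-dimethylbenzoic acid | OC(=O)c1c(C)c(Cl)c(OC)c(C)c1O
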